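## The problem

Target 27 is a (2S)-flavanone. Ring A (C4a to C8a) is fused to the dihydropyranone ring C, and ring B, a catechol, sits on C2. Ring A is a phloroglucinol whose three oxygens must end up different (free 5-OH, 7-OMe, ring oxygen O1), and the side chain must stand at C8, between O1 and the methoxy group. C2 is the only stereocentre, so nothing in the molecule can relay chirality to it and it has to come from a reagent or catalyst. It is also fragile: base opens a flavanone to the 2'-hydroxychalcone by β-elimination of O1, and acid can ionise the benzylic C2–O bond, and either path racemises C2. The side chain carries a trisubstituted (Z)-alkene, the less accessible geometry, and a primary allylic alcohol. This rules out hydrogenolysis and long exposure to strong acid. The free catechol is oxidisable and, as an electron donor, makes C2 more prone to ionise, so ring B has to travel in an electron-poor protected form. The feature that invites a late ring closure is that C4 is bonded to C4a, which is ortho to O1 and to the C5 oxygen and para to the C7 methoxy group. The only other position ortho to O1, C8, is already substituted, so an acid tethered through O1 can acylate C4a alone.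

## Retrosynthesis

**Protecting groups (27 ⇐ 26 ⇐ 25).** No skeletal bond is cut. The end game is limited to a buffered fluoride desilylation and a neutral deacetylation, because 27 tolerates neither base nor strong acid. Ring B is carried as the diacetate, C5–O as a TBS ether and the allylic oxygen as a TBDPS ether. The acetates keep ring B electron-poor while C2 is at risk; the two silyl groups leave together in 25 → 26.

**C4–C4a (25 ⇐ 23).** Cutting the aryl ketone bond gives the open (S)-3-aryloxy-3-arylpropanoic acid 23. The neighbouring cut, O1–C2 by oxa-Michael closure of a chalcone, is reversible and would leave the stereocentre to a late and less certain asymmetric cyclisation. The cut C2–C1' would need an asymmetric conjugate arylation of a fully substituted chromone. With C4–C4a the stereocentre is already in place in 23 and regiochemistry is dictated by the tether. The forward reaction must be fast and cold enough that the C2–O bond does not ionise.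

**O1–C2 (23 ⇐ 22 ⇐ 14 + 21).** The aryl ether bond is cut to phenol 14 and the (R)-β-hydroxy ester 21. A Mitsunobu reaction joins them with inversion. The ester is allyl so that it can be removed without hydroxide, which would expel the aryloxide by β-elimination and strip the acetates. This cut divides the molecule into two halves of similar size. It asks for clean SN2 substitution at a benzylic carbon flanked by an acidifying ester, which the electron-poor ring B should favour.

**The hydroxy ester (21 ⇐ 20 ⇐ 19 ⇐ 16 + 17; 16 ⇐ 15).** The carbinol stereocentre is traced to ketone 20, so that a catalytic transfer hydrogenation sets it. Ketone 20 comes from the racemic aldol-type adduct 19, and the C2–C3 bond of 19 is cut to 3,4-diacetoxybenzaldehyde 16 and allyl bromoacetate 17. A zinc enolate is chosen over a lithium enolate because it leaves aryl acetates alone. Aldehyde 16 is the diacetate of 3,4-dihydroxybenzaldehyde 15.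

**Side chain to ring A (14 ⇐ 10 + 4).** The bond between the benzylic carbon and the alkene carbon is cut. Benzyl alcohol 10 serves as a latent ortho-quinone methide 13, and vinyl iodide 4 supplies the alkenyl nucleophile 12. The alternative cut at the aryl–CH2 bond (aryl copper plus allylic bromide) needs two more steps for the bromide and a separate unmasking of the phenol. Here the (Z)-alkene is taken over intact from 4, and the phenol that becomes O1 is set free in the same operation.

**Ring A differentiation (10 ⇐ 9 ⇐ 8 ⇐ 7 ⇐ 5).** The formyl carbon of 7 is cut from 5-methoxyresorcinol 5. In 7 the hydroxyl next to the aldehyde is hydrogen-bonded and the other is not, so the two formerly equivalent hydroxyls of 5 can be told apart without a statistical step. The free one takes the TBS group (8) and the hydrogen-bonded one takes the carbonate (9). Reduction then gives 10. The formylation must enter between a hydroxyl and the methoxy group.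

**The (Z)-alkene (4 ⇐ 3 ⇐ 1).** The C–CH3 and C–I bonds of 3 are cut back to propargyl alcohol 1. An anti-carbometalation directed by the alkoxide places the metal, and then iodine, cis to the CH2O group. This is the relationship that becomes the (Z)-geometry of 27. Silylation gives 4.

## Roads not taken

**Alternative 1:** Ring A is cut at C8a–C8, C7–C6 and C8a–C4a. In the forward direction, cyclobutenone A2 and methoxyalkyne A3 are heated, and a vinylketene cascade ([2+2] addition, four-electron opening, six-electron closure) gives phenol A1.
- Merits: every ring-A substituent is placed by connectivity, no regioisomer can form, and the two ether oxygens arrive differentiated with the free hydroxyl only where O1 is needed. In regiochemical certainty this is better than the formylation of 5 in the chosen plan.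
- Weak points: A3 is a skipped enynol ether carrying the (Z)-alkene. It takes several steps to make and is exposed to propargyl–allyl isomerisation at the temperature of the annulation.
- A1 only reaches the stage of phenol 14, so ether formation and closure of ring C still have to follow.
- The ethyl ether at C5 would have to be cleaved at the end by a chelating Lewis acid in the presence of an allylic alcohol and the benzylic C2–O bond.
- Against its regiocontrol, the chosen plan sets an aromatic starting material, differentiation by a hydrogen bond in 7, and a C5 silyl group that leaves with fluoride.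

**Alternative 2:** Ring C is cut at C3–C4 and O1–C2. Salicylaldehyde A5 is converted, with an orthoester and a confined chiral Brønsted acid, into a 4-alkoxy ortho-quinone methide that adds styrene A6 to give the 2,4-cis flavan A4.
- Merits: ring C and the C2 stereocentre are made in one catalytic step from two simple halves, with no Mitsunobu reaction and no stoichiometric chiral information. In convergence and stereochemical economy this road is better.
- Weak points: A4 is at the flavan oxidation level. Its C4 ether must be hydrolysed and oxidised on an electron-rich ring that ionises readily at C4, with the side-chain alkene and allylic ether nearby.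
- The catalyst pocket must accept a salicylaldehyde with a large substituent next to the phenol, and an electron-rich styrene that tends to oligomerise under acid.
- A5 itself needs a regioselective formylation of a fully substituted ring.
- The chosen plan sets against this a transfer hydrogenation and a Mitsunobu inversion of predictable sense, and a ring closure that delivers the ketone directly.

**Alternative 3:** Ring A is cut at C8–C8a and C5–C4a. Diene A9 adds across the bromo-enone of the enantiopure dihydropyranone A8, and two eliminations (of bromide and of one methoxy group) aromatise the adduct to flavanone A7.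
- Merits: C2 is set first by a catalytic hetero-Diels–Alder reaction and never meets an ionising acid. The 5-hydroxyl arrives free and the 7-methoxy group by construction. On paper this is the most convergent road and it needs no protecting group at C5.
- Weak points: A8 is a vinylogous ester and therefore a sluggish dienophile. A9 bears the side chain on its nucleophilic terminus, which makes it hindered and hard to prepare with one geometry.
- The eliminations need base or heat, under which the pyranone can open by β-elimination of O1 and scramble C2.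
- The chosen plan sets against this a commercial aromatic ring A and reaction classes that are well tested on phloroglucinol ethers.

Key step: step 14

Remark: the double-bond descriptor of the target is read as the (Z)-alkene (ring CH2 and CH2OH on the same side) and C2 as S; all fragments are built to that reading.

## Route

Step 1
Reactants: 1 prop-2-yn-1-ol (propargyl alcohol)
Product: 3 (Z)-3-iodo-2-methylprop-2-en-1-ol, via alkenylmagnesium alkoxide 2 (not isolated)
Conditions: MeMgBr (3 equiv), CuI (10 mol%), THF, −10 °C → rt; then I2, −10 °C; aq NH4Cl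
Reagents that add atoms: methylmagnesium bromide, C[Mg]Br; iodine, II
Why: Copper-catalysed anti-carbomagnesiation of the propargylic magnesium alkoxide puts methyl on C2 and magnesium on C3 cis to the CH2O group through a five-membered chelate. Iodinolysis of the C–Mg bond goes with retention, which fixes the (Z)-geometry of the side chain.

Step 2
Reactants: 3 (Z)-3-iodo-2-methylprop-2-en-1-ol
Product: 4 (Z)-tert-butyl[(3-iodo-2-methylprop-2-en-1-yl)oxy]diphenylsilane
Conditions: TBDPSCl (1.1 equiv), imidazole, CH2Cl2, 0 °C → rt
Reagents that add atoms: tert-butyl(chloro)diphenylsilane, CC(C)(C)[Si](Cl)(c1ccccc1)c1ccccc1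
Why: Routine silylation of a primary alcohol. TBDPS is chosen over TBS because it is bulkier toward silyl migration in the alkenyl metal of step 7 and more tolerant of the acid released in step 14.

Step 3
Reactants: 5 5-methoxyresorcinol (5-methoxybenzene-1,3-diol)
Product: 7 2,4-dihydroxy-6-methoxybenzaldehyde, via aryl iminium chloride 6 (not isolated)
Conditions: POCl3 (1.1 equiv), DMF (1.5 equiv), MeCN, 0 °C → rt; then H2O, 50 °C
Reagents that add atoms: N,N-dimethylformamide, CN(C)C=O; water, O
Why: Vilsmeier–Haack formylation. The chloroiminium ion is expected to enter para to one hydroxyl and ortho to the other, the normal site for this phenol, and hydrolysis of 6 gives the aldehyde. Any isomer formylated between the two hydroxyls is removed at this stage.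

Step 4
Reactants: 7 2,4-dihydroxy-6-methoxybenzaldehyde
Product: 8 4-[(tert-butyldimethylsilyl)oxy]-2-hydroxy-6-methoxybenzaldehyde
Conditions: TBSCl (1.05 equiv), imidazole, CH2Cl2, 0 °C
Reagents that add atoms: tert-butyl(chloro)dimethylsilane, CC(C)(C)[Si](C)(C)Cl
Why: Selective silylation of 2,4-dihydroxybenzaldehydes. The 2-hydroxyl is locked in a hydrogen bond to the formyl group, so the free and more acidic 4-hydroxyl reacts. This differentiates the future C5 oxygen from the future O1.

Step 5
Reactants: 8 4-[(tert-butyldimethylsilyl)oxy]-2-hydroxy-6-methoxybenzaldehyde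
Product: 9 tert-butyl 5-[(tert-butyldimethylsilyl)oxy]-2-formyl-3-methoxyphenyl carbonate
Conditions: Boc2O (1.2 equiv), i-Pr2NEt, DMAP (cat.), THF, 0 °C → rt
Reagents that add atoms: di-tert-butyl dicarbonate, CC(C)(C)OC(=O)OC(=O)OC(C)(C)C
Why: DMAP-catalysed carbonate formation on the remaining phenol. It installs the ortho-OBoc group that later triggers quinone methide formation.

Step 6
Reactants: 9 tert-butyl 5-[(tert-butyldimethylsilyl)oxy]-2-formyl-3-methoxyphenyl carbonate
Product: 10 tert-butyl 5-[(tert-butyldimethylsilyl)oxy]-2-(hydroxymethyl)-3-methoxyphenyl carbonate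
Conditions: BH3·THF, THF, −10 → 0 °C; then pH 7 buffer
Reagents that add atoms: none
Why: Borane reduction of an aryl aldehyde. It proceeds through neutral alkoxyboranes, so no free alkoxide forms that could start carbonate transfer early, which is why alkoxide-forming hydrides are avoided; the carbonate and silyl ether are inert.

Step 7
Reactants: 10 tert-butyl 5-[(tert-butyldimethylsilyl)oxy]-2-(hydroxymethyl)-3-methoxyphenyl carbonate; 4 (Z)-tert-butyl[(3-iodo-2-methylprop-2-en-1-yl)oxy]diphenylsilane
Product: 14 5-[(tert-butyldimethylsilyl)oxy]-2-{(Z)-4-[(tert-butyldiphenylsilyl)oxy]-3-methylbut-2-en-1-yl}-3-methoxyphenol, via alkenyllithium 11 (not isolated), via alkenylmagnesium bromide 12 (not isolated), via ortho-quinone methide 13 (not isolated)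
Conditions: 4 (1.5 equiv), t-BuLi (3.0 equiv), Et2O, −78 °C; MgBr2·OEt2, −78 → 0 °C; added to 10 + t-BuMgCl (1.05 equiv), THF, −78 °C → rt; aq NH4Cl
Reagents that add atoms: none
Why: Anionic ortho-quinone methide generation from an ortho-OBoc benzyl alcohol with 1,4-addition of a Grignard reagent. The magnesium alkoxide of 10 takes over the carbonate, and the resulting phenoxide expels it to give 13. Iodine–lithium exchange, transmetalation and addition all go with retention at the alkenyl carbon, so the (Z)-alkene of 4 is carried into 14 and the phenol that becomes O1 is freed in the same step.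

Step 8
Reactants: 15 3,4-dihydroxybenzaldehyde
Product: 16 4-formyl-1,2-phenylene diacetate (3,4-diacetoxybenzaldehyde)
Conditions: Ac2O (2.5 equiv), pyridine, DMAP (cat.), CH2Cl2, 0 °C → rt
Reagents that add atoms: acetic anhydride, CC(=O)OC(C)=O
Why: Routine acetylation of a catechol. The acetates protect ring B from oxidation and make it electron-poor for steps 12 and 14.

Step 9
Reactants: 16 4-formyl-1,2-phenylene diacetate; 17 allyl bromoacetate (prop-2-en-1-yl 2-bromoacetate)
Product: 19 rac-allyl 3-(3,4-diacetoxyphenyl)-3-hydroxypropanoate, via Reformatsky zinc enolate 18 (not isolated)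
Conditions: Zn dust (TMSCl-activated), THF, 0 °C → rt; aq NH4Cl
Reagents that add atoms: none
Why: Reformatsky reaction. The zinc enolate adds to the aldehyde but is too mild to attack aryl acetates or the allyl ester, which a lithium enolate might do.

Step 10
Reactants: 19 rac-allyl 3-(3,4-diacetoxyphenyl)-3-hydroxypropanoate
Product: 20 allyl 3-(3,4-diacetoxyphenyl)-3-oxopropanoate
Conditions: Dess–Martin periodinane (1.3 equiv), CH2Cl2, 0 °C → rt
Reagents that add atoms: none
Why: Dess–Martin oxidation of a benzylic β-hydroxy ester to the β-keto ester under near-neutral conditions that leave the acetates and the allyl ester intact.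

Step 11
Reactants: 20 allyl 3-(3,4-diacetoxyphenyl)-3-oxopropanoate
Product: 21 allyl (R)-3-(3,4-diacetoxyphenyl)-3-hydroxypropanoate
Conditions: RuCl[(R,R)-TsDPEN](p-cymene) (1 mol%), HCO2H/Et3N (5:2), CH2Cl2, 30 °C
Reagents that add atoms: none
Why: Noyori asymmetric transfer hydrogenation of an aryl ketone. Hydride and proton are delivered in an outer-sphere six-membered transition state in which the aryl group sits against the arene ligand, so the (R,R)-catalyst should give the (R)-carbinol by analogy with acetophenone. The reagent does not reduce the allyl C=C or touch the acetates.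

Step 12
Reactants: 14 5-[(tert-butyldimethylsilyl)oxy]-2-{(Z)-4-[(tert-butyldiphenylsilyl)oxy]-3-methylbut-2-en-1-yl}-3-methoxyphenol; 21 allyl (R)-3-(3,4-diacetoxyphenyl)-3-hydroxypropanoate
Product: 22 allyl (S)-3-[5-(tert-butyldimethylsilyloxy)-2-{(Z)-4-(tert-butyldiphenylsilyloxy)-3-methylbut-2-en-1-yl}-3-methoxyphenoxy]-3-(3,4-diacetoxyphenyl)propanoate
Conditions: PPh3 (1.5 equiv), DIAD (1.5 equiv), 21 (1.3 equiv), toluene, −20 °C → rt
Reagents that add atoms: none
Why: Mitsunobu etherification. The phenoxide displaces the alkoxyphosphonium group by SN2, inverting the (R)-carbinol to the (S)-ether that becomes C2. The electron-poor diacetoxyphenyl ring disfavours ionisation of the benzylic carbon, and the non-polar solvent and low temperature are meant to hold back dehydration to the cinnamate.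

Step 13
Reactants: 22 allyl (S)-3-aryloxy-3-(3,4-diacetoxyphenyl)propanoate
Product: 23 (S)-3-[5-(tert-butyldimethylsilyloxy)-2-{(Z)-4-(tert-butyldiphenylsilyloxy)-3-methylbut-2-en-1-yl}-3-methoxyphenoxy]-3-(3,4-diacetoxyphenyl)propanoic acid
Conditions: Pd(PPh3)4 (5 mol%), N-methylaniline (3 equiv), THF, rt
Reagents that add atoms: none
Why: Tsuji–Trost deallylation. Zerovalent palladium ionises only the allyl ester and the weakly basic amine traps the allyl group. No hydroxide is present, so the aryloxide is not lost by β-elimination and the acetates stay; the allylic silyl ether is not a leaving group for palladium.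

Step 14
Reactants: 23 (S)-3-aryloxy-3-(3,4-diacetoxyphenyl)propanoic acid
Product: 25 (2S)-2-(3,4-diacetoxyphenyl)-5-[(tert-butyldimethylsilyl)oxy]-8-{(Z)-4-[(tert-butyldiphenylsilyl)oxy]-3-methylbut-2-en-1-yl}-7-methoxychroman-4-one, via mixed trifluoroacetic anhydride 24 (not isolated)
Conditions: (CF3CO)2O (3 equiv), CH2Cl2, 0 °C, short reaction time; cold aq NaHCO3
Reagents that add atoms: none
Why: The acid and trifluoroacetic anhydride give mixed anhydride 24, an acylium-like donor that is attacked by C4a to form a Wheland intermediate, which loses a proton to trifluoroacetate. The closest known reaction type is the trifluoroacetic-anhydride-mediated intramolecular Friedel–Crafts acylation that closes 3-aryloxypropanoic acids to chroman-4-ones and 3-aryloxy-3-arylpropanoic acids to flavanones. Ring C closes in a 6-exo-trig mode at the acyl carbon (O1–C2–C3–C4–C4a–C8a). No stereocentre is formed; C2 is carried over from 23. Site selectivity is needed and is secured by the tether, which reaches only the two positions ortho to O1, of which C8 is substituted. C4a is ortho to O1 and to the C5 silyloxy group and para to the C7 methoxy group, so closure should outrun intermolecular trifluoroacetylation at C6, and the new ketone then deactivates ring A against a second acylation. Integrity at C2 requires that the benzylic C2–O bond does not ionise in the acid that is released; the two acetoxy groups make ring B electron-poor, and low temperature and short contact time work in the same direction. The allylic oxygen carries the acid-tolerant TBDPS group, and a silyl group lost here would be replaced by a trifluoroacetate that falls off in the later deprotections.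

Step 15
Reactants: 25 protected (2S)-flavanone
Product: 26 (2S)-2-(3,4-diacetoxyphenyl)-5-hydroxy-8-[(Z)-4-hydroxy-3-methylbut-2-en-1-yl]-7-methoxychroman-4-one
Conditions: HF·pyridine, pyridine, THF, 0 °C → rt
Reagents that add atoms: none
Why: Buffered fluoride desilylation. It removes the primary TBDPS ether and the aryl TBS ether, whose cleavage is helped by the neighbouring C4 carbonyl. The medium is neither basic enough to open the flavanone nor acidic enough to ionise C2–O, and the aryl acetates are untouched.

Step 16
Reactants: 26 (2S)-2-(3,4-diacetoxyphenyl)-5-hydroxy-8-[(Z)-4-hydroxy-3-methylbut-2-en-1-yl]-7-methoxychroman-4-one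
Product: 27 (2S)-2-(3,4-dihydroxyphenyl)-5-hydroxy-8-[(Z)-4-hydroxy-3-methylbut-2-en-1-yl]-7-methoxychroman-4-one
Conditions: NH4OAc (excess), MeOH/H2O (4:1), rt
Reagents that add atoms: none
Why: Ammonium-acetate-promoted methanolysis of aryl acetates at near-neutral pH. It frees the catechol without the base that would open ring C to the chalcone and racemise C2.

## Compound list

1 | prop-2-yn-1-ol (propargyl alcohol) | C#CCO | starting material
2 | bromomagnesium (Z)-3-(bromomagnesio)-2-methylprop-2-en-1-olate | C/C(CO[Mg]Br)=C/[Mg]Br | intermediate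
3 | (Z)-3-iodo-2-methylprop-2-en-1-ol | C/C(CO)=C/I | intermediate
4 | (Z)-tert-butyl[(3-iodo-2-methylprop-2-en-1-yl)oxy]diphenylsilane | C/C(CO[Si](c1ccccc1)(c1ccccc1)C(C)(C)C)=C/I | intermediate
5 | 5-methoxyresorcinol (5-methoxybenzene-1,3-diol) | COc1cc(O)cc(O)c1 | starting material
6 | N-[(2,4-dihydroxy-6-methoxyphenyl)methylidene]-N-methylmethanaminium chloride | COc1cc(O)cc(O)c1C=[N+](C)C.[Cl-] | intermediate
7 | 2,4-dihydroxy-6-methoxybenzaldehyde | COc1cc(O)cc(O)c1C=O | intermediate
8 | 4-[(tert-butyldimethylsilyl)oxy]-2-hydroxy-6-methoxybenzaldehyde | COc1cc(O[Si](C)(C)C(C)(C)C)cc(O)c1C=O | intermediate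
9 | tert-butyl 5-[(tert-butyldimethylsilyl)oxy]-2-formyl-3-methoxyphenyl carbonate | COc1cc(O[Si](C)(C)C(C)(C)C)cc(OC(=O)OC(C)(C)C)c1C=O | intermediate
10 | tert-butyl 5-[(tert-butyldimethylsilyl)oxy]-2-(hydroxymethyl)-3-methoxyphenyl carbonate | COc1cc(O[Si](C)(C)C(C)(C)C)cc(OC(=O)OC(C)(C)C)c1CO | intermediate
11 | (Z)-{3-[(tert-butyldiphenylsilyl)oxy]-2-methylprop-1-en-1-yl}lithium | [Li]/C=C(/C)CO[Si](c1ccccc1)(c1ccccc1)C(C)(C)C | intermediate
12 | (Z)-{3-[(tert-butyldiphenylsilyl)oxy]-2-methylprop-1-en-1-yl}magnesium bromide | Br[Mg]/C=C(/C)CO[Si](c1ccccc1)(c1ccccc1)C(C)(C)C | intermediate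
13 | 3-[(tert-butyldimethylsilyl)oxy]-5-methoxy-6-methylidenecyclohexa-2,4-dien-1-one | C=C1C(=O)C=C(O[Si](C)(C)C(C)(C)C)C=C1OC | intermediate
14 | 5-[(tert-butyldimethylsilyl)oxy]-2-{(Z)-4-[(tert-butyldiphenylsilyl)oxy]-3-methylbut-2-en-1-yl}-3-methoxyphenol | COc1cc(O[Si](C)(C)C(C)(C)C)cc(O)c1C/C=C(/C)CO[Si](c1ccccc1)(c1ccccc1)C(C)(C)C | intermediate
15 | 3,4-dihydroxybenzaldehyde | O=Cc1ccc(O)c(O)c1 | starting material
16 | 4-formyl-1,2-phenylene diacetate (3,4-diacetoxybenzaldehyde) | CC(=O)Oc1ccc(C=O)cc1OC(C)=O | intermediate
17 | allyl bromoacetate (prop-2-en-1-yl 2-bromoacetate) | C=CCOC(=O)CBr | starting material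
18 | bromo[2-oxo-2-(prop-2-en-1-yloxy)ethyl]zinc (Reformatsky reagent) | C=CCOC(=O)C[Zn]Br | intermediate
19 | rac-allyl 3-(3,4-diacetoxyphenyl)-3-hydroxypropanoate | C=CCOC(=O)CC(O)c1ccc(OC(C)=O)c(OC(C)=O)c1 | intermediate
20 | allyl 3-(3,4-diacetoxyphenyl)-3-oxopropanoate | C=CCOC(=O)CC(=O)c1ccc(OC(C)=O)c(OC(C)=O)c1 | intermediate
21 | allyl (R)-3-(3,4-diacetoxyphenyl)-3-hydroxypropanoate | C=CCOC(=O)C[C@@H](O)c1ccc(OC(C)=O)c(OC(C)=O)c1 | intermediate
22 | allyl (S)-3-[5-(tert-butyldimethylsilyloxy)-2-{(Z)-4-(tert-butyldiphenylsilyloxy)-3-methylbut-2-en-1-yl}-3-methoxyphenoxy]-3-(3,4-diacetoxyphenyl)propanoate | C=CCOC(=O)C[C@H](Oc1cc(O[Si](C)(C)C(C)(C)C)cc(OC)c1C/C=C(/C)CO[Si](c1ccccc1)(c1ccccc1)C(C)(C)C)c1ccc(OC(C)=O)c(OC(C)=O)c1 | intermediate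
23 | (S)-3-[5-(tert-butyldimethylsilyloxy)-2-{(Z)-4-(tert-butyldiphenylsilyloxy)-3-methylbut-2-en-1-yl}-3-methoxyphenoxy]-3-(3,4-diacetoxyphenyl)propanoic acid | OC(=O)C[C@H](Oc1cc(O[Si](C)(C)C(C)(C)C)cc(OC)c1C/C=C(/C)CO[Si](c1ccccc1)(c1ccccc1)C(C)(C)C)c1ccc(OC(C)=O)c(OC(C)=O)c1 | intermediate
24 | mixed anhydride of 23 with trifluoroacetic acid | O=C(OC(=O)C(F)(F)F)C[C@H](Oc1cc(O[Si](C)(C)C(C)(C)C)cc(OC)c1C/C=C(/C)CO[Si](c1ccccc1)(c1ccccc1)C(C)(C)C)c1ccc(OC(C)=O)c(OC(C)=O)c1 | intermediate
25 | (2S)-2-(3,4-diacetoxyphenyl)-5-[(tert-butyldimethylsilyl)oxy]-8-{(Z)-4-[(tert-butyldiphenylsilyl)oxy]-3-methylbut-2-en-1-yl}-7-methoxychroman-4-one | COc1cc(O[Si](C)(C)C(C)(C)C)c2c(c1C/C=C(/C)CO[Si](c1ccccc1)(c1ccccc1)C(C)(C)C)O[C@H](c1ccc(OC(C)=O)c(OC(C)=O)c1)CC2=O | intermediate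
26 | (2S)-2-(3,4-diacetoxyphenyl)-5-hydroxy-8-[(Z)-4-hydroxy-3-methylbut-2-en-1-yl]-7-methoxychroman-4-one | COc1cc(O)c2c(c1C/C=C(/C)CO)O[C@H](c1ccc(OC(C)=O)c(OC(C)=O)c1)CC2=O | intermediate
27 | (2S)-2-(3,4-dihydroxyphenyl)-5-hydroxy-8-[(Z)-4-hydroxy-3-methylbut-2-en-1-yl]-7-methoxychroman-4-one | COc1cc(O)c2c(c1C/C=C(/C)CO)O[C@H](c1ccc(O)c(O)c1)CC2=O | target

## Step count and least certain steps

Total: 16 steps (side chain 2, phenol 5, hydroxy ester 4, union and end game 5). Longest linear sequence: 10 steps (5 → 27 through steps 3–7 and 12–16).

**Step 14 (key step).** The most likely failure is ionisation of the benzylic C2–O bond in the trifluoroacetic acid that the activation releases. This would erode the configuration at C2 or lead to β-elimination of the phenol. Acid-induced loss of silyl groups or slow trifluoroacetylation of ring A at C6 are lesser risks. The fallback removes free Brønsted acid by separating activation from ring closure. It sets out from 23, which is converted under neutral conditions with 1-chloro-N,N,2-trimethylprop-1-en-1-amine into the acid chloride (S)-3-aryloxy-3-(3,4-diacetoxyphenyl)propanoyl chloride F1. F1 is closed with SnCl4 at −78 °C in CH2Cl2 in the presence of 2,6-di-tert-butyl-4-methylpyridine as proton trap. The fallback comes back to the route at 25.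

**Step 12.** The activated β-hydroxy ester may dehydrate to the cinnamate instead of being substituted, because the α-hydrogens are acidic and the phenol is hindered by its ortho substituent. Partial ionisation at the benzylic carbon would lower the enantiomeric purity. The fallback replaces the phosphonium leaving group by a strained carboxylate and sets out from 21. Deallylation (Pd(PPh3)4, N-methylaniline) gives (R)-3-(3,4-diacetoxyphenyl)-3-hydroxypropanoic acid F2. Carboxyl activation with benzenesulfonyl chloride in pyridine closes F2 with retention to the β-lactone (R)-4-(3,4-diacetoxyphenyl)oxetan-2-one F3. The sodium phenoxide of 14 (NaH, THF, 0 °C) opens F3 at the benzylic carbon by alkyl–oxygen cleavage with inversion. A β-lactone enolate is stereoelectronically unable to eliminate, which is the point of the change. The main risk of this fallback is acetyl transfer from ring B to the phenoxide. It comes back to the route at 23 and makes step 13 unnecessary.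

**Step 7.** The quinone methide 13 may form before the alkenyl nucleophile is at hand and then dimerise, or it may take up the tert-butyl group of the base. The alkenyl metal may also lose geometry or suffer oxygen-to-carbon silyl migration if it warms as the lithium species. The fallback forms the aryl–CH2 bond instead and sets out from 5 and 4.
- Monosilylation of 5 (TBSCl, one equivalent, recycling) gives 3-[(tert-butyldimethylsilyl)oxy]-5-methoxyphenol F4. MOMCl and i-Pr2NEt convert it into tert-butyl[3-methoxy-5-(methoxymethoxy)phenoxy]dimethylsilane F5.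
- From 4, iodine–lithium exchange and addition to paraformaldehyde give (Z)-4-[(tert-butyldiphenylsilyl)oxy]-3-methylbut-2-en-1-ol F6. CBr4 and PPh3 turn it into (Z)-[(4-bromo-2-methylbut-2-en-1-yl)oxy](tert-butyl)diphenylsilane F7.
- Lithiation of F5 between the two directing ether groups (n-BuLi, TMEDA) takes place away from the bulky silyl ether. Transmetalation with CuBr·SMe2 and alkylation with F7 give the methoxymethyl ether of 14, F8.
- The acetal of F8 is removed with TMSOTf and 2,2'-bipyridyl followed by water. The fallback comes back to the route at 14.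

**Step 3.** Formylation may also occur between the two hydroxyl groups, or twice, which would cost material at the very start and complicate purification. The fallback fixes the site by directed metalation. It sets out from 5 and uses 3-[(tert-butyldimethylsilyl)oxy]-5-methoxyphenol F4 and its methoxymethyl ether F5, prepared as described for step 7. F5 is lithiated between the methoxymethoxy and methoxy groups and quenched with DMF to give 4-[(tert-butyldimethylsilyl)oxy]-2-methoxy-6-(methoxymethoxy)benzaldehyde F9. Mild acid removes the acetal next to the formyl group. The fallback comes back to the route at 8 and makes steps 3 and 4 unnecessary.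

## Further compounds

F1 | step 14 | (S)-3-[5-(tert-butyldimethylsilyloxy)-2-{(Z)-4-(tert-butyldiphenylsilyloxy)-3-methylbut-2-en-1-yl}-3-methoxyphenoxy]-3-(3,4-diacetoxyphenyl)propanoyl chloride | ClC(=O)C[C@H](Oc1cc(O[Si](C)(C)C(C)(C)C)cc(OC)c1C/C=C(/C)CO[Si](c1ccccc1)(c1ccccc1)C(C)(C)C)c1ccc(OC(C)=O)c(OC(C)=O)c1
F2 | step 12 | (R)-3-(3,4-diacetoxyphenyl)-3-hydroxypropanoic acid | OC(=O)C[C@@H](O)c1ccc(OC(C)=O)c(OC(C)=O)c1
F3 | step 12 | (R)-4-(3,4-diacetoxyphenyl)oxetan-2-one | O=C1C[C@H](c2ccc(OC(C)=O)c(OC(C)=O)c2)O1
F4 | step 7 | 3-[(tert-butyldimethylsilyl)oxy]-5-methoxyphenol | COc1cc(O)cc(O[Si](C)(C)C(C)(C)C)c1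
F5 | step 7 | tert-butyl[3-methoxy-5-(methoxymethoxy)phenoxy]dimethylsilane | COCOc1cc(OC)cc(O[Si](C)(C)C(C)(C)C)c1
F6 | step 7 | (Z)-4-[(tert-butyldiphenylsilyl)oxy]-3-methylbut-2-en-1-ol | C/C(CO[Si](c1ccccc1)(c1ccccc1)C(C)(C)C)=C/CO
F7 | step 7 | (Z)-[(4-bromo-2-methylbut-2-en-1-yl)oxy](tert-butyl)diphenylsilane | C/C(CO[Si](c1ccccc1)(c1ccccc1)C(C)(C)C)=C/CBr
F8 | step 7 | tert-butyl[4-{(Z)-4-[(tert-butyldiphenylsilyl)oxy]-3-methylbut-2-en-1-yl}-3-methoxy-5-(methoxymethoxy)phenoxy]dimethylsilane | COCOc1cc(O[Si](C)(C)C(C)(C)C)cc(OC)c1C/C=C(/C)CO[Si](c1ccccc1)(c1ccccc1)C(C)(C)C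
F9 | step 3 | 4-[(tert-butyldimethylsilyl)oxy]-2-methoxy-6-(methoxymethoxy)benzaldehyde | COCOc1cc(O[Si](C)(C)C(C)(C)C)cc(OC)c1C=O
A1 | alternative 1 | 5-ethoxy-3-methoxy-2-[(Z)-4-(tert-butyldimethylsilyloxy)-3-methylbut-2-enyl]phenol | CCOc1cc(OC)c(C/C=C(/C)CO[Si](C)(C)C(C)(C)C)c(O)c1
A2 | alternative 1 | 3-ethoxycyclobut-2-en-1-one | CCOC1=CC(=O)C1
A3 | alternative 1 | (Z)-tert-butyl[(6-methoxy-2-methylhex-2-en-5-yn-1-yl)oxy]dimethylsilane | COC#CC/C=C(/C)CO[Si](C)(C)C(C)(C)C
A4 | alternative 2 | silyl-protected (2S)-2,4-cis-4-methoxyflavan: (2S)-2-[3,4-bis(tert-butyldimethylsilyloxy)phenyl]-5-(tert-butyldimethylsilyloxy)-8-[(Z)-4-(tert-butyldimethylsilyloxy)-3-methylbut-2-enyl]-4,7-dimethoxychroman, 2,4-cis | COc1cc(O[Si](C)(C)C(C)(C)C)c2c(c1C/C=C(/C)CO[Si](C)(C)C(C)(C)C)O[C@H](c1ccc(O[Si](C)(C)C(C)(C)C)c(O[Si](C)(C)C(C)(C)C)c1)C[C@@H]2OC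
A5 | alternative 2 | 6-(tert-butyldimethylsilyloxy)-2-hydroxy-4-methoxy-3-[(Z)-4-(tert-butyldimethylsilyloxy)-3-methylbut-2-enyl]benzaldehyde | COc1cc(O[Si](C)(C)C(C)(C)C)c(C=O)c(O)c1C/C=C(/C)CO[Si](C)(C)C(C)(C)C
A6 | alternative 2 | 3,4-bis(tert-butyldimethylsilyloxy)styrene | C=Cc1ccc(O[Si](C)(C)C(C)(C)C)c(O[Si](C)(C)C(C)(C)C)c1
A7 | alternative 3 | (2S)-2-[3,4-bis(tert-butyldimethylsilyloxy)phenyl]-5-hydroxy-8-[(Z)-4-(tert-butyldimethylsilyloxy)-3-methylbut-2-enyl]-7-methoxychroman-4-one | COc1cc(O)c2c(c1C/C=C(/C)CO[Si](C)(C)C(C)(C)C)O[C@H](c1ccc(O[Si](C)(C)C(C)(C)C)c(O[Si](C)(C)C(C)(C)C)c1)CC2=O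
A8 | alternative 3 | (S)-5-bromo-2-[3,4-bis(tert-butyldimethylsilyloxy)phenyl]-2,3-dihydro-4H-pyran-4-one | O=C1C[C@@H](c2ccc(O[Si](C)(C)C(C)(C)C)c(O[Si](C)(C)C(C)(C)C)c2)OC=C1Br
A9 | alternative 3 | (6Z)-8-(tert-butyldimethylsilyloxy)-1,3-dimethoxy-7-methyl-1-(trimethylsilyloxy)octa-1,3,6-triene | COC(O[Si](C)(C)C)=CC(OC)=CC/C=C(/C)CO[Si](C)(C)C(C)(C)C
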